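**Retrosynthetic overview**
1. Target 26 ⇐ tri-MOM benzofuran 25 by global MOM removal as the last step.
2. The furan ring is the only ring formed (both benzene rings are bought); it is closed late by Cu-catalysed intramolecular O-arylation of the enolate of 2-bromobenzyl aryl ketone 24.
3. Ketone 24 ⇐ β-keto ester 23 ⇐ aldol 22; the key C–C bond (future benzofuran C2–C3) comes from an intermolecular aldol addition of the lithium enolate of arylacetate 20 to aldehyde 15.
4. Aldehyde 15 ⇐ methyl 3,5-dihydroxybenzoate: MOM protection, reduction, 2,6-dibromination, two Br/Li-exchange prenylations, oxidation.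
5. Ester 20 ⇐ 2-(2-bromo-4-methoxyphenyl)acetic acid: demethylation, esterification, MOM protection.

Assumption: Mulberrofuran V has no stereocentre and no stereogenic double bond, so the "single enantiomer" is the achiral compound itself; the two stereocentres of aldol 22 are formed unselectively and are erased in steps 13 and 14.

**Route**

Step 1
Reactants: 1 methyl 3,5-dihydroxybenzoate; 2 chloromethyl methyl ether (MOMCl)
Product: 3 methyl 3,5-bis(methoxymethoxy)benzoate
Conditions: MOMCl (2.5 equiv), i-Pr2NEt (3 equiv), CH2Cl2, 0 °C → rt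
Reagents that add atoms: chloromethyl methyl ether, COCCl
Why: O-alkylation of both phenols (MOM protection) gives base-stable acetals that survive hydride, organolithium and enolate chemistry and later stabilise the ortho-aryllithiums by chelation.

Step 2
Reactants: 3 methyl 3,5-bis(methoxymethoxy)benzoate
Product: 4 [3,5-bis(methoxymethoxy)phenyl]methanol
Conditions: LiAlH4, THF, 0 °C; Fieser work-up
Reagents that add atoms: none
Why: LiAlH4 ester reduction gives the benzylic alcohol, and MOM acetals are inert to hydride.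

Step 3
Reactants: 4 [3,5-bis(methoxymethoxy)phenyl]methanol; 5 N-bromosuccinimide
Product: 6 [2,6-dibromo-3,5-bis(methoxymethoxy)phenyl]methanol
Conditions: NBS (2.05 equiv), MeCN, 0 °C → rt, dark
Reagents that add atoms: N-bromosuccinimide, O=C1CCC(=O)N1Br
Why: Electrophilic aromatic bromination goes para to each OMOM group (C2 and C6) rather than to the crowded C4 between them, as known for 3,5-dialkoxybenzyl systems, and NBS leaves only neutral succinimide so the MOM groups survive.

Step 4
Reactants: 6 [2,6-dibromo-3,5-bis(methoxymethoxy)phenyl]methanol; 7 tert-butyldimethylsilyl chloride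
Product: 8 {[2,6-dibromo-3,5-bis(methoxymethoxy)phenyl]methoxy}(tert-butyl)dimethylsilane
Conditions: TBSCl, imidazole, DMF, rt
Reagents that add atoms: tert-butyldimethylsilyl chloride, CC(C)(C)[Si](C)(C)Cl
Why: Imidazole-mediated silylation masks the primary OH before organolithium chemistry; silyl triflates are avoided because they attack MOM ethers.

Step 5
Reactants: 8 {[2,6-dibromo-3,5-bis(methoxymethoxy)phenyl]methoxy}(tert-butyl)dimethylsilane; 9 1-bromo-3-methylbut-2-ene (prenyl bromide)
Product: 11 {[2-bromo-3,5-bis(methoxymethoxy)-6-(3-methylbut-2-en-1-yl)phenyl]methoxy}(tert-butyl)dimethylsilane, via aryllithium 10 (not isolated)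
Conditions: n-BuLi (1.05 equiv), THF, −78 °C; CuBr·SMe2 (0.2 equiv); prenyl bromide (1.5 equiv), −78 → 0 °C
Reagents that add atoms: 1-bromo-3-methylbut-2-ene, CC(C)=CCBr
Why: One equivalent of n-BuLi effects a single Br/Li exchange to an OMOM-chelated aryllithium, and copper-catalysed SN2 allylation with prenyl bromide gives the linear prenyl arene; keeping the anion at −78 °C prevents O→C silyl migration.

Step 6
Reactants: 11 {[2-bromo-3,5-bis(methoxymethoxy)-6-(3-methylbut-2-en-1-yl)phenyl]methoxy}(tert-butyl)dimethylsilane; 9 1-bromo-3-methylbut-2-ene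
Product: 13 tert-butyl{[3,5-bis(methoxymethoxy)-2,6-bis(3-methylbut-2-en-1-yl)phenyl]methoxy}dimethylsilane, via aryllithium 12 (not isolated)
Conditions: n-BuLi (1.1 equiv), THF, −78 °C; CuBr·SMe2 (0.2 equiv); prenyl bromide (1.5 equiv), −78 → 0 °C
Reagents that add atoms: 1-bromo-3-methylbut-2-ene, CC(C)=CCBr
Why: The same Br/Li exchange and Cu-catalysed SN2 allylation installs the second prenyl group on the remaining bromide.

Step 7
Reactants: 13 tert-butyl{[3,5-bis(methoxymethoxy)-2,6-bis(3-methylbut-2-en-1-yl)phenyl]methoxy}dimethylsilane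
Product: 14 [3,5-bis(methoxymethoxy)-2,6-bis(3-methylbut-2-en-1-yl)phenyl]methanol
Conditions: TBAF, THF, 0 °C → rt
Reagents that add atoms: none
Why: Fluoride-driven desilylation frees the benzylic alcohol without touching MOM ethers or prenyl groups.

Step 8
Reactants: 14 [3,5-bis(methoxymethoxy)-2,6-bis(3-methylbut-2-en-1-yl)phenyl]methanol
Product: 15 3,5-bis(methoxymethoxy)-2,6-bis(3-methylbut-2-en-1-yl)benzaldehyde
Conditions: Dess–Martin periodinane (1.2 equiv), CH2Cl2, 0 °C → rt
Reagents that add atoms: none
Why: Dess–Martin oxidation stops cleanly at the aldehyde even for a hindered benzylic alcohol and tolerates trisubstituted alkenes and acetals.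

Step 9
Reactants: 16 2-(2-bromo-4-methoxyphenyl)acetic acid
Product: 17 2-(2-bromo-4-hydroxyphenyl)acetic acid
Conditions: BBr3 (3 equiv), CH2Cl2, −78 °C → rt; then H2O
Reagents that add atoms: none
Why: BBr3 cleavage of the aryl methyl ether is done here, before any acid-sensitive group exists, so that the phenol can later be released under mild conditions.

Step 10
Reactants: 17 2-(2-bromo-4-hydroxyphenyl)acetic acid; 18 methanol
Product: 19 methyl 2-(2-bromo-4-hydroxyphenyl)acetate
Conditions: MeOH, H2SO4 (cat.), reflux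
Reagents that add atoms: methanol, CO
Why: Fischer esterification converts only the carboxylic acid; the phenol does not esterify under these conditions.

Step 11
Reactants: 19 methyl 2-(2-bromo-4-hydroxyphenyl)acetate; 2 chloromethyl methyl ether
Product: 20 methyl 2-[2-bromo-4-(methoxymethoxy)phenyl]acetate
Conditions: MOMCl (1.5 equiv), i-Pr2NEt (2 equiv), CH2Cl2, 0 °C → rt
Reagents that add atoms: chloromethyl methyl ether, COCCl
Why: MOM protection removes the acidic phenol proton so that a single equivalent of base forms the ester enolate cleanly.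

Step 12
Reactants: 20 methyl 2-[2-bromo-4-(methoxymethoxy)phenyl]acetate; 15 3,5-bis(methoxymethoxy)-2,6-bis(3-methylbut-2-en-1-yl)benzaldehyde
Product: 22 methyl 2-[2-bromo-4-(methoxymethoxy)phenyl]-3-hydroxy-3-[3,5-bis(methoxymethoxy)-2,6-bis(3-methylbut-2-en-1-yl)phenyl]propanoate (racemic syn/anti mixture), via lithium enolate 21 (not isolated)
Conditions: LDA (1.15 equiv), THF, −78 °C; then 15, −78 °C; AcOH/THF quench at −78 °C
Reagents that add atoms: none
Why: Intermolecular aldol addition of a preformed lithium ester enolate to a non-enolisable aldehyde joins the two fragments; the two new stereocentres form unselectively, which is irrelevant because both are removed later, and the cold acidic quench suppresses retro-aldol and dehydration.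

Step 13
Reactants: 22 the aldol adduct (syn/anti mixture)
Product: 23 methyl 2-[2-bromo-4-(methoxymethoxy)phenyl]-3-oxo-3-[3,5-bis(methoxymethoxy)-2,6-bis(3-methylbut-2-en-1-yl)phenyl]propanoate (racemic, keto/enol mixture)
Conditions: Dess–Martin periodinane (1.2 equiv), CH2Cl2, rt
Reagents that add atoms: none
Why: Dess–Martin oxidation of the secondary benzylic alcohol gives the β-keto ester, merging both diastereomers into one compound.

Step 14
Reactants: 23 the β-keto ester
Product: 24 2-[2-bromo-4-(methoxymethoxy)phenyl]-1-[3,5-bis(methoxymethoxy)-2,6-bis(3-methylbut-2-en-1-yl)phenyl]ethan-1-one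
Conditions: LiCl (3 equiv), DMSO, H2O, 140 °C
Reagents that add atoms: none
Why: Krapcho dealkoxycarbonylation (chloride SN2 demethylation, then loss of CO2) works under neutral conditions that spare MOM ethers, prenyl groups and the aryl bromide, and removes the last stereocentre.

Step 15
Reactants: 24 the 2-bromobenzyl aryl ketone
Product: 25 2-[3,5-bis(methoxymethoxy)-2,6-bis(3-methylbut-2-en-1-yl)phenyl]-6-(methoxymethoxy)-1-benzofuran
Conditions: CuI (10 mol %), K3PO4 (2 equiv), DMF, 105 °C, N2
Reagents that add atoms: none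
Why: Cu-catalysed intramolecular Ullmann-type O-arylation of the ketone enolate closes the furan ring under purely basic conditions, and the less crowded enolate geometry places the oxygen cis to the bromoarene.

Step 16
Reactants: 25 the tri-MOM benzofuran
Product: 26 Mulberrofuran V, 5-(6-hydroxy-1-benzofuran-2-yl)-4,6-bis(3-methylbut-2-en-1-yl)benzene-1,3-diol
Conditions: 3 M aq. HCl, MeOH, rt; stop at full conversion
Reagents that add atoms: none
Why: Acid-catalysed acetal methanolysis removes all three MOM groups at room temperature, where protonation of the prenyl alkenes (chroman formation) is much slower than acetal cleavage.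

**Compound list**
1 | methyl 3,5-dihydroxybenzoate | COC(=O)c1cc(O)cc(O)c1 | starting material
2 | chloromethyl methyl ether (MOMCl) | COCCl | starting material
3 | methyl 3,5-bis(methoxymethoxy)benzoate | COC(=O)c1cc(OCOC)cc(OCOC)c1 | intermediate
4 | [3,5-bis(methoxymethoxy)phenyl]methanol | OCc1cc(OCOC)cc(OCOC)c1 | intermediate
5 | N-bromosuccinimide | O=C1CCC(=O)N1Br | starting material
6 | [2,6-dibromo-3,5-bis(methoxymethoxy)phenyl]methanol | OCc1c(Br)c(OCOC)cc(OCOC)c1Br | intermediate
7 | tert-butyldimethylsilyl chloride | CC(C)(C)[Si](C)(C)Cl | starting material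
8 | {[2,6-dibromo-3,5-bis(methoxymethoxy)phenyl]methoxy}(tert-butyl)dimethylsilane | CC(C)(C)[Si](C)(C)OCc1c(Br)c(OCOC)cc(OCOC)c1Br | intermediate
9 | 1-bromo-3-methylbut-2-ene (prenyl bromide) | CC(C)=CCBr | starting material
10 | [3-bromo-2-{[(tert-butyldimethylsilyl)oxy]methyl}-4,6-bis(methoxymethoxy)phenyl]lithium | CC(C)(C)[Si](C)(C)OCc1c([Li])c(OCOC)cc(OCOC)c1Br | intermediate
11 | {[2-bromo-3,5-bis(methoxymethoxy)-6-(3-methylbut-2-en-1-yl)phenyl]methoxy}(tert-butyl)dimethylsilane | CC(C)(C)[Si](C)(C)OCc1c(CC=C(C)C)c(OCOC)cc(OCOC)c1Br | intermediate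
12 | [2-{[(tert-butyldimethylsilyl)oxy]methyl}-4,6-bis(methoxymethoxy)-3-(3-methylbut-2-en-1-yl)phenyl]lithium | CC(C)(C)[Si](C)(C)OCc1c(CC=C(C)C)c(OCOC)cc(OCOC)c1[Li] | intermediate
13 | tert-butyl{[3,5-bis(methoxymethoxy)-2,6-bis(3-methylbut-2-en-1-yl)phenyl]methoxy}dimethylsilane | CC(C)(C)[Si](C)(C)OCc1c(CC=C(C)C)c(OCOC)cc(OCOC)c1CC=C(C)C | intermediate
14 | [3,5-bis(methoxymethoxy)-2,6-bis(3-methylbut-2-en-1-yl)phenyl]methanol | OCc1c(CC=C(C)C)c(OCOC)cc(OCOC)c1CC=C(C)C | intermediate
15 | 3,5-bis(methoxymethoxy)-2,6-bis(3-methylbut-2-en-1-yl)benzaldehyde | O=Cc1c(CC=C(C)C)c(OCOC)cc(OCOC)c1CC=C(C)C | intermediate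
16 | 2-(2-bromo-4-methoxyphenyl)acetic acid | COc1ccc(CC(=O)O)c(Br)c1 | starting material
17 | 2-(2-bromo-4-hydroxyphenyl)acetic acid | Oc1ccc(CC(=O)O)c(Br)c1 | intermediate
18 | methanol | CO | starting material
19 | methyl 2-(2-bromo-4-hydroxyphenyl)acetate | COC(=O)Cc1ccc(O)cc1Br | intermediate
20 | methyl 2-[2-bromo-4-(methoxymethoxy)phenyl]acetate | COC(=O)Cc1ccc(OCOC)cc1Br | intermediate
21 | lithium enolate of 20 | COC(O[Li])=Cc1ccc(OCOC)cc1Br | intermediate
22 | methyl 2-[2-bromo-4-(methoxymethoxy)phenyl]-3-hydroxy-3-[3,5-bis(methoxymethoxy)-2,6-bis(3-methylbut-2-en-1-yl)phenyl]propanoate (racemic, syn/anti mixture) | COC(=O)C(c1ccc(OCOC)cc1Br)C(O)c1c(CC=C(C)C)c(OCOC)cc(OCOC)c1CC=C(C)C | intermediate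
23 | methyl 2-[2-bromo-4-(methoxymethoxy)phenyl]-3-oxo-3-[3,5-bis(methoxymethoxy)-2,6-bis(3-methylbut-2-en-1-yl)phenyl]propanoate (racemic) | COC(=O)C(c1ccc(OCOC)cc1Br)C(=O)c1c(CC=C(C)C)c(OCOC)cc(OCOC)c1CC=C(C)C | intermediate
24 | 2-[2-bromo-4-(methoxymethoxy)phenyl]-1-[3,5-bis(methoxymethoxy)-2,6-bis(3-methylbut-2-en-1-yl)phenyl]ethan-1-one | O=C(Cc1ccc(OCOC)cc1Br)c1c(CC=C(C)C)c(OCOC)cc(OCOC)c1CC=C(C)C | intermediate
25 | 2-[3,5-bis(methoxymethoxy)-2,6-bis(3-methylbut-2-en-1-yl)phenyl]-6-(methoxymethoxy)-1-benzofuran | COCOc1ccc2cc(-c3c(CC=C(C)C)c(OCOC)cc(OCOC)c3CC=C(C)C)oc2c1 | intermediate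
26 | Mulberrofuran V (achiral) | CC(C)=CCc1c(O)cc(O)c(CC=C(C)C)c1-c1cc2ccc(O)cc2o1 | target

**Totals**
Total step count: 16.
Longest linear sequence: 13 steps (steps 1–8, then 12–16); the arylacetate branch is 3 steps (9–11).

**Three steps most likely to fail, each with a fallback**

Step 5 (and its twin, step 6). The risks are incomplete exchange, some SN2′ (reverse-prenyl) product, or silyl migration if the anion warms. The fallback avoids aryllithiums and sets out from dibromide 8. Prenyl bromide 9 is converted with Zn dust/LiCl in THF into 3-methylbut-2-enylzinc bromide F1. F1 is coupled twice with 8 in a Pd-catalysed, linear-selective Negishi coupling (CPhos-type palladacycle precatalyst, THF, rt). This gives diprenyl silyl ether 13 directly, where the route resumes at step 7.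

Step 12. The di-ortho-substituted, electron-rich aldehyde may add sluggishly or the aldolate may revert. The fallback replaces the reversible aldol/oxidation pair by an irreversible enolate acylation and sets out from aldehyde 15. Pinnick oxidation (NaClO2, NaH2PO4, 2-methyl-2-butene, t-BuOH/H2O) gives 3,5-bis(methoxymethoxy)-2,6-bis(3-methylbut-2-en-1-yl)benzoic acid F2. Cyanuric fluoride/pyridine in CH2Cl2 converts it into the compact, highly electrophilic 3,5-bis(methoxymethoxy)-2,6-bis(3-methylbut-2-en-1-yl)benzoyl fluoride F3. C-acylation of lithium enolate 21 (2.2 equiv, THF, −78 → 0 °C; crossed Claisen condensation, driven by deprotonation of the product) gives β-keto ester 23, and the route resumes at step 14.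

Step 16. Brønsted acid can cyclise the ortho-prenylphenols to 2,2-dimethylchromans. The fallback cleaves the acetals by silyl transfer instead of protic acid and sets out from 25. TMSOTf/2,2′-bipyridyl in CH2Cl2 (0 °C → rt) converts the three aromatic MOM ethers into 2-[2,6-bis(3-methylbut-2-en-1-yl)-3,5-bis(trimethylsilyloxy)phenyl]-6-(trimethylsilyloxy)-1-benzofuran F4. Adding water at rt hydrolyses the aryl silyl ethers and gives target 26.

**Further compounds**
F1 | step 5 | 3-methylbut-2-enylzinc bromide | CC(C)=CC[Zn]Br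
F2 | step 12 | 3,5-bis(methoxymethoxy)-2,6-bis(3-methylbut-2-en-1-yl)benzoic acid | OC(=O)c1c(CC=C(C)C)c(OCOC)cc(OCOC)c1CC=C(C)C
F3 | step 12 | 3,5-bis(methoxymethoxy)-2,6-bis(3-methylbut-2-en-1-yl)benzoyl fluoride | FC(=O)c1c(CC=C(C)C)c(OCOC)cc(OCOC)c1CC=C(C)C
F4 | step 16 | 2-[2,6-bis(3-methylbut-2-en-1-yl)-3,5-bis(trimethylsilyloxy)phenyl]-6-(trimethylsilyloxy)-1-benzofuran | C[Si](C)(C)Oc1ccc2cc(-c3c(CC=C(C)C)c(O[Si](C)(C)C)cc(O[Si](C)(C)C)c3CC=C(C)C)oc2c1
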